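Amounts first: the flask holds 0.10 M of J and L at a loading of 0.01 mol%, and the question is how much J that L gets through by 12 h.

| setting | spring | winter | dawn | flask |
|---|---|---|---|---|
| J | 0.10 M | 0.10 M | 0.20 M | 0.10 M |
| L | 0.005 mol% | 0.0075 mol% | 0.01 mol% | 0.01 mol% |
| remark | run made earlier | run made earlier | run made earlier |  |
| time |  |  |  | 12 h |

- spring (time / h: G / %, J / %, E / %): 1.00: 4.3, 95.0, 0; 2.50: 9.3, 90.7, 1.7; 6.00: 14.2, 83.4, 1.1; 15.0: 12.1, 84.2, 3.6
- winter (time / h: G / %, J / %, E / %): 2.00: 11.9, 85.9, 1.2; 5.00: 18.6, 78.9, 1.2; 10.0: 19.6, 75.3, 2.2; 15.0: 19.1, 73.5, 5.9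
- dawn (time / h: G / %, J / %, E / %): 1.00: 12.4, 83.4, 0.5; 2.50: 22.8, 75.0, 0; 6.00: 32.5, 64.2, 3.7; 15.0: 30.2, 58.2, 9.0

(readings scatter by 1 percentage point)

- how much G the flask holds at 12 h, in percent of the J charged
- how much J the flask holds at 12 h, in percent of the J charged
- how much E the flask holds at 12 h, in percent of the J charged



J levels off well short of zero: spring reads 83.4% and then 84.2%. I therefore assume that L decays by first-order loss with rate constant d and treat each last J reading as the stall. I also take the binding of J to L as fast and in balance, so that the rate per J is k times L, divided by one plus J/K (Michaelis–Menten saturation, with K the half-saturating amount of J). Integrating over the decay of L gives this: ln(charge/J) + (charge − J)/K equals k/d times the molar L charged.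

Dawn has 4.00 times spring's molar L, but its logarithm is 3.15 times spring's, and the second term has to cover the difference. Requiring that ratio of the full sums gives a reading of K = 0.139 M. Spring's sum, the reach of its charge of L, is then 0.286, and reach scales with molar L. Winter's last J gives 0.498 where scaling gives 0.428, so my J carries a few points of doubt.

The flask has twice spring's molar L, so its reach is 0.571. Linearising the logarithm gives J near 66.8%, and one Newton step gives 70.0% at the stall, which I take as my J for the flask at 12 h. For the split, E makes up 23.0% of G plus E in dawn's last reading. Scaling that linearly to 12 h gives E 5.51% and leaves G 24.5%.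

The forecast gives G 29%, E 5% and J 65%, lower than my J, and its grounds open with “The runs stall because L dies”.

The flask gives J 68.8%, G 25.2% and E 6.06%.

    J + L → G + L, rate k1*[J]*[L]/(1 + ([J]/Km1)) (0.0810 M, k = 27000 /M/h)
    G → E (k = 0.0230 /h)
    L → Q (k = 0.350 /h)

Put back into the sum, the flask's J gives 0.598 against the reach of 0.571. Now take the neighbouring flask with 0.040 M of J at the same loading. Its molar L is lower than the flask's, so its reach is 0.228. The first guess is 82.3%, and the Newton step gives J 83.5%. At 12.0 h that neighbour holds J 81.0%, G 15.3% and E 3.67%, with 1.50% of its L left.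

The numbers in the tables were generated by integration with constants of no real substance; scatter was added.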